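**Retrosynthetic overview** (daucane numbering: C1 = C–Me, C2/C3 = ring CH2, C4 = C(OH)iPr, C5 = ring-fusion CH, C6 = CH–O-ester, C7 = CH2, C8 = C(=C14H2), C9 = CHOH, C10 = CH2)
1. Target ⇒ phenol de-acetylation ⇒ seven-membered ring closed last at C8–C9 by intramolecular Nozaki–Hiyama–Kishi addition of a vinyl bromide to the C9 aldehyde (sets C9).
2. C6–C7 and C6–O come from chelation-controlled 2-bromoallylation of a β-hydroxy aldehyde with 2,3-dibromopropene (C7/C8/C14 linchpin); the vanillate is put on before ring closure.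
3. The cyclopentane (C4–C5 bond; C1, C4, C5 in one step) comes from a desymmetrising amine-catalysed 5-enolexo aldol of an achiral keto-dialdehyde.
4. The keto-dialdehyde comes from ozonolysis of a diallyl ketone, made by radical conjugate addition of the tertiary oxalate of 4-methylhepta-1,6-dien-4-ol to isopropyl vinyl ketone.
5. Ring order: cyclopentane first (step 4), cycloheptane last (step 7).

Assumption: 1, 4, 10 and 12 are taken as catalogue compounds, and the sense of induction of proline in step 4 is taken from the Houk–List enamine model (if it proves opposite, L-proline replaces D-proline with no other change).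

**Route**

Step 1
Reactants: 1 4-methylhepta-1,6-dien-4-ol
Product: 3 cesium 2-[(4-methylhepta-1,6-dien-4-yl)oxy]-2-oxoacetate, via methyl oxalate 2 (not isolated)
Conditions: ClC(O)CO2Me, Et3N, DMAP (cat.), CH2Cl2, 0 °C to rt; then CsOH (1.0 equiv), THF/H2O, rt
Reagents that add atoms: methyl chlorooxoacetate COC(=O)C(Cl)=O; cesium hydroxide [Cs+].[OH-]
Why: O-acylation of the tertiary alcohol by the reactive oxalyl half-ester chloride, then selective saponification of the unhindered methyl ester, gives the bench-stable tertiary cesium oxalate; no stereocentre.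

Step 2
Reactants: 3 cesium 2-[(4-methylhepta-1,6-dien-4-yl)oxy]-2-oxoacetate, 4 isopropyl vinyl ketone (4-methylpent-1-en-3-one)
Product: 5 2,6-dimethyl-6-(prop-2-en-1-yl)non-8-en-3-one
Conditions: Ir[dF(CF3)ppy]2(dtbbpy)PF6 (1 mol %), 4 (1.5 equiv), H2O (10 equiv), DME/DMF 3:1, blue LEDs, 60 °C
Reagents that add atoms: none
Why: Photoredox oxidation of the oxalate and loss of two CO2 give the tertiary radical, which adds to the vinyl ketone (Giese addition, then reduction and protonation of the α-keto radical) to build the quaternary carbon; the radical has only 3-exo/4-endo options on its own allyl groups; product achiral.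

Step 3
Reactants: 5 2,6-dimethyl-6-(prop-2-en-1-yl)non-8-en-3-one
Product: 7 3-methyl-3-(4-methyl-3-oxopentyl)pentanedial, via bis-ozonide 6 (not isolated)
Conditions: O3, CH2Cl2, −78 °C; then Me2S, −78 °C to rt; used crude
Reagents that add atoms: ozone [O-][O+]=O
Why: Ozonolysis with reductive work-up cleaves both terminal alkenes to two enantiotopic CH2CHO arms and leaves the ketone alone; product achiral (prochiral at the quaternary carbon).

Step 4
Reactants: 7 3-methyl-3-(4-methyl-3-oxopentyl)pentanedial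
Product: 9 (1R,2R,5R)-2-(2,2-dimethoxyethyl)-5-hydroxy-2-methyl-5-(propan-2-yl)cyclopentane-1-carbaldehyde, via aldol dialdehyde 8 (not isolated)
Conditions: D-proline (20 mol %), DMSO/CHCl3 1:4, 0.05 M, 4 °C; then HC(OMe)3, MeOH, PPTS (10 mol %), 0 °C
Reagents that add atoms: trimethyl orthoformate COC(OC)OC; methanol CO
Why: Proposed new method: desymmetrising enamine-catalysed 5-enolexo aldolisation of a prochiral bis(formylmethyl) quaternary carbon onto an unactivated dialkyl ketone – D-proline forms the E-enamine of either CH2CHO arm, which adds through a carboxylic-acid-bridged (Houk–List-type) transition state to the isopropyl ketone five atoms away (the only other intramolecular aldehyde–aldehyde mode would give a cyclobutane); the acid bridge holds the enamine carbon and the ketone oxygen syn, so CHO and the new tertiary OH end up cis (C5, C4), the catalyst fixes the enamine face (C5), and the ring-forming transition state selects the arm that puts the small methyl rather than the second CH2CHO arm next to the enamine (C1), so the C1 quaternary, C5 and C4 centres are set together; the closest known reactions are proline-catalysed 6- and 5-enolexo aldolisations of dialdehydes and keto-aldehydes and the Hajos–Parrish desymmetrisation; the in-situ acetal formation then takes only the unhindered CH2CHO group, because the other formyl group sits on a carbon flanked by two fully substituted carbons.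

Step 5
Reactants: 9 (1R,2R,5R)-2-(2,2-dimethoxyethyl)-5-hydroxy-2-methyl-5-(propan-2-yl)cyclopentane-1-carbaldehyde, 10 2,3-dibromoprop-1-ene
Product: 11 (1R,2S,3R)-2-[(1S)-3-bromo-1-hydroxybut-3-en-1-yl]-3-(2,2-dimethoxyethyl)-3-methyl-1-(propan-2-yl)cyclopentan-1-ol
Conditions: In powder (1.5 equiv), 10 (1.5 equiv), THF/H2O 1:1, rt
Reagents that add atoms: none
Why: Barbier-type indium allylation: indium inserts only into the allylic C–Br bond (vinyl C–Br untouched) and the allylindium adds to the one free aldehyde through the indium chelate of C4–OH and C6=O, from the face opposite the C1 quaternary carbon and its syn methyl, which gives 6S (chelation-controlled allylation of a β-hydroxy aldehyde); the acetal keeps C9 out of the reaction and prevents lactol formation.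

Step 6
Reactants: 11 (1R,2S,3R)-2-[(1S)-3-bromo-1-hydroxybut-3-en-1-yl]-3-(2,2-dimethoxyethyl)-3-methyl-1-(propan-2-yl)cyclopentan-1-ol, 12 4-(acetyloxy)-3-methoxybenzoic acid
Product: 15 (1S)-3-bromo-1-[(1S,2R,5R)-2-hydroxy-5-methyl-5-(2-oxoethyl)-2-(propan-2-yl)cyclopentyl]but-3-en-1-yl 4-(acetyloxy)-3-methoxybenzoate, via acid chloride 13 (not isolated), via acetal ester 14 (not isolated)
Conditions: 12, (COCl)2, DMF (cat.), CH2Cl2, rt, concentrate; then 11, pyridine, DMAP (0.2 equiv), CH2Cl2, 0 °C to rt; then THF/2 M aq HCl 5:1, 0 °C to rt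
Reagents that add atoms: water O (aldehyde oxygen of 15); oxalyl chloride O=C(Cl)C(=O)Cl (chlorine of 13 only)
Why: Acid chloride formation and DMAP-catalysed esterification take the secondary C6–OH and leave the tertiary C4–OH; brief aqueous acid then hydrolyses the dimethyl acetal without harming the esters, and with O6 acylated and C4–OH trans to the CH2CHO arm no lactol can form; no stereocentre is changed.

Step 7
Reactants: 15 (1S)-3-bromo-1-[(1S,2R,5R)-2-hydroxy-5-methyl-5-(2-oxoethyl)-2-(propan-2-yl)cyclopentyl]but-3-en-1-yl 4-(acetyloxy)-3-methoxybenzoate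
Product: 16 (3R,3aS,4S,7S,8aR)-3,7-dihydroxy-8a-methyl-6-methylidene-3-(propan-2-yl)decahydroazulen-4-yl 4-(acetyloxy)-3-methoxybenzoate
Conditions: CrCl2 (6 equiv), NiCl2 (5 mol %), degassed DMSO, 0.005 M, rt
Reagents that add atoms: none
Why: Intramolecular Nozaki–Hiyama–Kishi reaction: Ni inserts into the vinyl C–Br bond, transmetalation gives an alkenylchromium(III) that adds only to the aldehyde (esters and the free tertiary OH are tolerated) and closes the seven-membered ring; in the chair-like closure the O–Cr group at C9 sits pseudo-equatorial to avoid the 1,3-diaxial contact with the axial angular methyl on C1, which gives the 9S (9α) alcohol trans to that methyl.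

Step 8
Reactants: 16 (3R,3aS,4S,7S,8aR)-3,7-dihydroxy-8a-methyl-6-methylidene-3-(propan-2-yl)decahydroazulen-4-yl 4-(acetyloxy)-3-methoxybenzoate
Product: 17 (3R,3aS,4S,7S,8aR)-3,7-dihydroxy-8a-methyl-6-methylidene-3-(propan-2-yl)decahydroazulen-4-yl 4-hydroxy-3-methoxybenzoate (target; daucane 1R,4R,5S,6S,9S)
Conditions: K2CO3 (0.3 equiv), MeOH, 0 °C, 20 min; NH4Cl quench
Reagents that add atoms: none
Why: Methanolysis (transesterification) of the aryl acetate is far faster than that of the hindered secondary vanillate, and the phenoxide formed deactivates the vanillate carbonyl further; no stereocentre is touched.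

**Compound list**
1 | 4-methylhepta-1,6-dien-4-ol | C=CCC(C)(O)CC=C | starting material
2 | methyl 4-methylhepta-1,6-dien-4-yl oxalate | C=CCC(C)(CC=C)OC(=O)C(=O)OC | intermediate
3 | cesium 2-[(4-methylhepta-1,6-dien-4-yl)oxy]-2-oxoacetate | C=CCC(C)(CC=C)OC(=O)C(=O)[O-].[Cs+] | intermediate
4 | 4-methylpent-1-en-3-one (isopropyl vinyl ketone) | C=CC(=O)C(C)C | starting material
5 | 2,6-dimethyl-6-(prop-2-en-1-yl)non-8-en-3-one | CC(C)C(=O)CCC(C)(CC=C)CC=C | intermediate
6 | 2,6-dimethyl-7-(1,2,4-trioxolan-3-yl)-6-[(1,2,4-trioxolan-3-yl)methyl]heptan-3-one (bis-ozonide, isomer mixture) | CC(C)C(=O)CCC(C)(CC1OCOO1)CC1OCOO1 | intermediate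
7 | 3-methyl-3-(4-methyl-3-oxopentyl)pentanedial | CC(C)C(=O)CCC(C)(CC=O)CC=O | intermediate
8 | 2-[(1R,2R,3R)-2-formyl-3-hydroxy-1-methyl-3-(propan-2-yl)cyclopentyl]acetaldehyde | O=C[C@@H]1[C@](C)(CC[C@@]1(O)C(C)C)CC=O | intermediate
9 | (1R,2R,5R)-2-(2,2-dimethoxyethyl)-5-hydroxy-2-methyl-5-(propan-2-yl)cyclopentane-1-carbaldehyde | O=C[C@@H]1[C@](C)(CC[C@@]1(O)C(C)C)CC(OC)OC | intermediate
10 | 2,3-dibromoprop-1-ene | C=C(Br)CBr | starting material
11 | (1R,2S,3R)-2-[(1S)-3-bromo-1-hydroxybut-3-en-1-yl]-3-(2,2-dimethoxyethyl)-3-methyl-1-(propan-2-yl)cyclopentan-1-ol | C=C(Br)C[C@H](O)[C@@H]1[C@](C)(CC[C@@]1(O)C(C)C)CC(OC)OC | intermediate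
12 | 4-(acetyloxy)-3-methoxybenzoic acid | CC(=O)Oc1ccc(cc1OC)C(=O)O | starting material
13 | 4-(acetyloxy)-3-methoxybenzoyl chloride | CC(=O)Oc1ccc(cc1OC)C(Cl)=O | intermediate
14 | (1S)-3-bromo-1-[(1S,2R,5R)-5-(2,2-dimethoxyethyl)-2-hydroxy-5-methyl-2-(propan-2-yl)cyclopentyl]but-3-en-1-yl 4-(acetyloxy)-3-methoxybenzoate | C=C(Br)C[C@H](OC(=O)c1ccc(OC(C)=O)c(OC)c1)[C@@H]2[C@](C)(CC[C@@]2(O)C(C)C)CC(OC)OC | intermediate
15 | (1S)-3-bromo-1-[(1S,2R,5R)-2-hydroxy-5-methyl-5-(2-oxoethyl)-2-(propan-2-yl)cyclopentyl]but-3-en-1-yl 4-(acetyloxy)-3-methoxybenzoate | C=C(Br)C[C@H](OC(=O)c1ccc(OC(C)=O)c(OC)c1)[C@@H]2[C@](C)(CC[C@@]2(O)C(C)C)CC=O | intermediate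
16 | (3R,3aS,4S,7S,8aR)-3,7-dihydroxy-8a-methyl-6-methylidene-3-(propan-2-yl)decahydroazulen-4-yl 4-(acetyloxy)-3-methoxybenzoate | C=C1C[C@H](OC(=O)c2ccc(OC(C)=O)c(OC)c2)[C@@H]3[C@](C)(CC[C@@]3(O)C(C)C)C[C@@H]1O | intermediate
17 | (3R,3aS,4S,7S,8aR)-3,7-dihydroxy-8a-methyl-6-methylidene-3-(propan-2-yl)decahydroazulen-4-yl 4-hydroxy-3-methoxybenzoate | C=C1C[C@H](OC(=O)c2ccc(O)c(OC)c2)[C@@H]2[C@](C)(CC[C@@]2(O)C(C)C)C[C@@H]1O | target

**Step count and risks**
Total step count: 8. Longest linear sequence: 8 (steps 1–8; 12 is bought).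

Step 4 (the proposed new desymmetrising aldol) is the most likely to fail. The risks are the reverse cyclisation (ketone enamine onto an aldehyde), loss of water to the cyclopentene carbaldehyde, and weak discrimination of the two arms (C1 epimer). The fallback uses known chemistry, sets out from 4 and comes back at 15. Enone 4 and commercial racemic 2-methylpent-4-enal (C=CCC(C)C=O) are joined by known chiral primary-amine (amine–thiourea) enamine catalysis of α-branched aldehyde Michael additions. This gives the quaternary aldehyde (2R)-2,6-dimethyl-5-oxo-2-(prop-2-en-1-yl)heptanal F1, with C1 set by the catalyst. Wittig reaction with Ph3P=CHOMe gives the enol ether (6R)-8-methoxy-2,6-dimethyl-6-(prop-2-en-1-yl)oct-7-en-3-one F2, and THF/aq HCl gives the homologated aldehyde (3R)-3,7-dimethyl-6-oxo-3-(prop-2-en-1-yl)octanal F3. D-Proline-catalysed 5-enolexo aldolisation, now with a single donor arm and only diastereoselective, gives (1R,2R,5R)-2-hydroxy-5-methyl-2-(propan-2-yl)-5-(prop-2-en-1-yl)cyclopentane-1-carbaldehyde F4. Indium and 10, as in step 5, give (1R,2S,3R)-2-[(1S)-3-bromo-1-hydroxybut-3-en-1-yl]-3-methyl-1-(propan-2-yl)-3-(prop-2-en-1-yl)cyclopentan-1-ol F5. Acylation with 13 gives (1S)-3-bromo-1-[(1S,2R,5R)-2-hydroxy-5-methyl-2-(propan-2-yl)-5-(prop-2-en-1-yl)cyclopentyl]but-3-en-1-yl 4-(acetyloxy)-3-methoxybenzoate F6. OsO4 (cat.)/NaIO4/2,6-lutidine then cleaves the allyl group, the electron-poor vinyl bromide reacting much more slowly, to give 15. In this fallback the allyl group serves as the latent C9 aldehyde, so no acetal is needed.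

Step 5 (indium 2-bromoallylation) is the second risk: the aldehyde is hindered, and Felkin-type addition could compete with the chelate and give the 6R epimer. The fallback sets out from 9 and comes back at 11, and replaces substrate (chelate) control by catalyst control in a closed allylboration transition state. Aldehyde 9 is treated with 2-(2-bromoprop-2-en-1-yl)-4,4,5,5-tetramethyl-1,3,2-dioxaborolane and a chiral BINOL-phosphoric acid (TRIP, 5 mol %, enantiomer chosen for 6S) in toluene with 4 Å sieves at −30 °C. This gives the borate 2-{[(1S)-3-bromo-1-[(1S,2R,5R)-5-(2,2-dimethoxyethyl)-2-hydroxy-5-methyl-2-(propan-2-yl)cyclopentyl]but-3-en-1-yl]oxy}-4,4,5,5-tetramethyl-1,3,2-dioxaborolane F7, which is hydrolysed on aqueous work-up to 11.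

Step 7 (NHK closure) is the third risk: the seven-membered ring closure may be slow with a vinyl bromide, and the C9 configuration rests on a conformational argument. The fallback sets out from 15 and comes back at 17, and sets C9 by inversion instead of by the C–C bond formation. If the closure gives mainly the 9-epimer (3R,3aS,4S,7R,8aR)-3,7-dihydroxy-8a-methyl-6-methylidene-3-(propan-2-yl)decahydroazulen-4-yl 4-(acetyloxy)-3-methoxybenzoate F8, Mitsunobu reaction with chloroacetic acid (PPh3, DIAD, toluene, 0 °C) inverts C9. This gives (3R,3aS,4S,7S,8aR)-7-[(chloroacetyl)oxy]-3-hydroxy-8a-methyl-6-methylidene-3-(propan-2-yl)decahydroazulen-4-yl 4-(acetyloxy)-3-methoxybenzoate F9. K2CO3/MeOH at 0 °C then removes the chloroacetate and the aryl acetate together to give 17.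

**Further compounds**
F1 | step 4 | (2R)-2,6-dimethyl-5-oxo-2-(prop-2-en-1-yl)heptanal | O=C[C@](C)(CCC(=O)C(C)C)CC=C
F2 | step 4 | (6R)-8-methoxy-2,6-dimethyl-6-(prop-2-en-1-yl)oct-7-en-3-one (E/Z mixture) | COC=C[C@](C)(CCC(=O)C(C)C)CC=C
F3 | step 4 | (3R)-3,7-dimethyl-6-oxo-3-(prop-2-en-1-yl)octanal | O=CC[C@](C)(CCC(=O)C(C)C)CC=C
F4 | step 4 | (1R,2R,5R)-2-hydroxy-5-methyl-2-(propan-2-yl)-5-(prop-2-en-1-yl)cyclopentane-1-carbaldehyde | O=C[C@@H]1[C@](C)(CC[C@@]1(O)C(C)C)CC=C
F5 | step 4 | (1R,2S,3R)-2-[(1S)-3-bromo-1-hydroxybut-3-en-1-yl]-3-methyl-1-(propan-2-yl)-3-(prop-2-en-1-yl)cyclopentan-1-ol | C=C(Br)C[C@H](O)[C@@H]1[C@](C)(CC[C@@]1(O)C(C)C)CC=C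
F6 | step 4 | (1S)-3-bromo-1-[(1S,2R,5R)-2-hydroxy-5-methyl-2-(propan-2-yl)-5-(prop-2-en-1-yl)cyclopentyl]but-3-en-1-yl 4-(acetyloxy)-3-methoxybenzoate | C=C(Br)C[C@H](OC(=O)c1ccc(OC(C)=O)c(OC)c1)[C@@H]2[C@](C)(CC[C@@]2(O)C(C)C)CC=C
F7 | step 5 | 2-{[(1S)-3-bromo-1-[(1S,2R,5R)-5-(2,2-dimethoxyethyl)-2-hydroxy-5-methyl-2-(propan-2-yl)cyclopentyl]but-3-en-1-yl]oxy}-4,4,5,5-tetramethyl-1,3,2-dioxaborolane | C=C(Br)C[C@H](OB1OC(C)(C)C(C)(C)O1)[C@@H]2[C@](C)(CC[C@@]2(O)C(C)C)CC(OC)OC
F8 | step 7 | (3R,3aS,4S,7R,8aR)-3,7-dihydroxy-8a-methyl-6-methylidene-3-(propan-2-yl)decahydroazulen-4-yl 4-(acetyloxy)-3-methoxybenzoate | C=C1C[C@H](OC(=O)c2ccc(OC(C)=O)c(OC)c2)[C@@H]3[C@](C)(CC[C@@]3(O)C(C)C)C[C@H]1O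
F9 | step 7 | (3R,3aS,4S,7S,8aR)-7-[(chloroacetyl)oxy]-3-hydroxy-8a-methyl-6-methylidene-3-(propan-2-yl)decahydroazulen-4-yl 4-(acetyloxy)-3-methoxybenzoate | C=C1C[C@H](OC(=O)c2ccc(OC(C)=O)c(OC)c2)[C@@H]3[C@](C)(CC[C@@]3(O)C(C)C)C[C@@H]1OC(=O)CCl
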